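The plan disconnects the norbornane at C8–C4 together with a temporary C19–C5 bond (carbons numbered C1–C20 as in the target SMILES). A crossed (2+2) photocycloaddition of cyclopentenone 10 closes ring C (C4–C8) and a cyclobutane at once and fixes the quaternary bridgehead C8 from C6. It exploits that, in ring D (C6, C7, C8, C19, C20), C8 is β and C19 α to the C20 carbonyl, while the allene carbons C4 and C5 hang on C6; the C19–C5 bond is then cut reductively. Precursor 10 is a 3-alkylcyclopent-2-enone with a 3-methylbuta-1,2-dienyl group on C6 and an acetal-ended chain on C8. Rings A and B arise by transannular bromocyclisation.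

Key step: step 4

Remark on the chemistry: ring A = C11, C13, C14, C15, C16, C18 and ring B = C8, C9, C10, C11, C18, C19; exo is the norbornane face on the side of the C7 bridge; anti addition to the (S)-acetate 1 leads to (5R)-10 and to C6 of the target, so no structure needed correction; because C6–H of 10 is α to the ketone and next to the allene, 10 is made under buffered conditions and irradiated without storage.

Step 1
Reactants: 1 (S)-4-acetoxycyclopent-2-en-1-one; 2 3-methylbuta-1,2-diene
Product: 6 (S)-4-(3-methylbuta-1,2-dienyl)cyclopent-2-en-1-one, via allenyllithium 3 (not isolated), via lithium diallenylcuprate 4 (not isolated), via trans-acetoxy ketone adduct 5 (not isolated)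
Conditions: 2, n-BuLi, THF, −78 to −30 °C; CuI, −40 °C; 1, −78 °C; aq NH4Cl; then Et3N, CH2Cl2, 0 °C
Reagents that add atoms: none
Why: Conjugate addition of the homocuprate occurs anti to the acetoxy group and transfers the allenyl terminus (propargylic transfer would build a quaternary carbon), and E1cB loss of acetate then relocates the enone, so the new stereocentre (future C6) is set by the departing acetate.

Step 2
Reactants: 6 (S)-4-(3-methylbuta-1,2-dienyl)cyclopent-2-en-1-one; 7 2-(2-bromoethyl)-1,3-dioxolane
Product: 9 (4S)-1-[2-(1,3-dioxolan-2-yl)ethyl]-4-(3-methylbuta-1,2-dienyl)cyclopent-2-en-1-ol (both C1 epimers), via Grignard reagent 8 (not isolated)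
Conditions: 7, Mg, THF, 25 °C; then 6, THF, −78 to 0 °C
Reagents that add atoms: none
Why: Grignard 1,2-addition to the enone carbonyl gives the tertiary allylic alcohol, whose carbinol configuration is irrelevant because step 3 erases it.

Step 3
Reactants: 9 tertiary allylic alcohol
Product: 10 (5R)-5-(3-methylbuta-1,2-dienyl)-3-[2-(1,3-dioxolan-2-yl)ethyl]cyclopent-2-en-1-one
Conditions: [C5H5NH][CrO3Cl], NaOAc, 4 Å molecular sieves, CH2Cl2, 20 °C
Reagents that add atoms: pyridinium chlorochromate, c1cc[nH+]cc1.[O-][Cr](=O)(=O)Cl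
Why: Oxidative 1,3-transposition of the tertiary allylic alcohol (Dauben–Babler oxidation, a [3,3] shift of the chromate ester followed by oxidation) puts the carbonyl C20 next to C6 and the chain on the β-carbon C8, while the acetate buffer protects the enolisable C6 and the acetal.

Step 4
Reactants: 10 (5R)-5-(3-methylbuta-1,2-dienyl)-3-[2-(1,3-dioxolan-2-yl)ethyl]cyclopent-2-en-1-one
Product: 11 crossed photoadduct 1-[2-(1,3-dioxolan-2-yl)ethyl]-7-(propan-2-ylidene)tricyclo[3.2.0.0(3,6)]heptan-4-one
Conditions: hν (366 nm), CH2Cl2 (5 mM), argon, 0 °C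
Reagents that add atoms: none
Why: Excitation gives the triplet enone, whose β-carbon C8 bonds first to the central allene carbon C4 (1,5-closure, rule of five), leaving a diradical made of the α-keto radical at C19 and an allyl radical over C5–C4–C2, and after spin inversion C19 combines with C5. The closest known reaction type is the intramolecular crossed (2+2) photocycloaddition of enones with allenes or alkenes held by a two-atom tether, which gives bicyclo[2.1.1]hexanes. Ring C (C4–C8) closes as a five-membered ring at C8, and the four-membered ring C19–C5–C4–C8 closes by radical recombination. C8 is controlled by C6 because the allene can reach only the enone face on which it sits, and C19 and C5 are then dictated by the cage. The step needs crossed and not straight regiochemistry, which the two-atom link (C7, C6) between C8 and the allene secures, and closure at the other allyl terminus would still converge in step 5.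

Step 5
Reactants: 11 crossed photoadduct
Product: 12 4-[2-(1,3-dioxolan-2-yl)ethyl]-5-(propan-2-ylidene)bicyclo[2.2.1]heptan-2-one
Conditions: SmI2, THF–MeOH, −78 °C
Reagents that add atoms: none
Why: Single-electron reduction gives the C20 ketyl, which breaks the α–β bond C19–C5 that overlaps with the carbonyl π system and is shared by both four-membered rings (reductive fragmentation of an α-keto cyclobutane), and the samarium enolate and allyl-samarium are protonated at C19 and C5 without touching a stereocentre.

Step 6
Reactants: 12 isopropylidene norbornanone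
Product: 13 4-[2-(1,3-dioxolan-2-yl)ethyl]-5-endo-isopropylbicyclo[2.2.1]heptan-2-one
Conditions: H2 (10 bar), [Ir(cod)(PCy3)(py)]PF6 (5 mol %), CH2Cl2, 25 °C
Reagents that add atoms: none
Why: Homogeneous hydrogenation of the tetrasubstituted exocyclic alkene delivers hydrogen to C4 from the open exo face, which sets the isopropyl group on C4 endo, and the ketone and acetal are inert.

Step 7
Reactants: 13 endo-isopropyl norbornanone; 14 methacrolein
Product: 16 aldol adduct, 13 bearing a 1-hydroxy-2-methylprop-2-enyl group exo on C19 (both C18 epimers), via lithium enolate 15 (not isolated)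
Conditions: LiN(i-Pr)2, THF, −78 °C; then 14, −78 °C; AcOH
Reagents that add atoms: none
Why: Aldol addition of the only possible enolate (C19, since bridgehead C6 cannot enolise) to the aldehyde takes place on the exo face away from the endo isopropyl group, which sets C19 with H endo and C18 exo.

Step 8
Reactants: 16 aldol adduct
Product: 18 ketone bearing an (E)-2-methyl-3-(phenylsulfinyl)prop-1-enyl group exo on C19 (both sulfur epimers), via allylic sulfenate ester 17 (not isolated)
Conditions: PhSCl, Et3N, CH2Cl2, −78 to 0 °C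
Reagents that add atoms: benzenesulfenyl chloride, ClSc1ccccc1
Why: O-sulfenylation and [2,3]-sigmatropic sulfenate-to-sulfoxide rearrangement (reverse Mislow–Evans) move sulfur to C15 and create the C16=C18 alkene, the reversible shift favouring the (E) isomer with C19 trans to C15, and the mild base does not enolise C19.

Step 9
Reactants: 18 allylic sulfoxide ketone
Product: 19 endo-C20 alcohol of 18
Conditions: NaBH4, MeOH, −20 °C
Reagents that add atoms: none
Why: Hydride reduction of the norbornanone from the exo face gives the endo alcohol (sets C20) and removes the enolisable ketone before any strong base is used.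

Step 10
Reactants: 19 hydroxy sulfoxide
Product: 20 hydroxy sulfone (C15–SO2Ph)
Conditions: (NH4)6Mo7O24·4H2O (5 mol %), H2O2, EtOH, 0 to 20 °C
Reagents that add atoms: hydrogen peroxide, OO
Why: Molybdate-catalysed S-oxidation takes the sulfoxide to the sulfone chemoselectively beside the trisubstituted alkene, the alcohol and the acetal.

Step 11
Reactants: 20 hydroxy sulfone
Product: 21 tert-butyldimethylsilyl ether of 20 (C20–OTBS)
Conditions: TBSOTf, 2,6-lutidine, CH2Cl2, 0 °C
Reagents that add atoms: tert-butyldimethylsilyl triflate, CC(C)(C)[Si](C)(C)OS(=O)(=O)C(F)(F)F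
Why: Silylation of the hindered secondary alcohol with the silyl triflate protects C20–OH against the aluminium reagents and the amide base used later.

Step 12
Reactants: 21 silyl ether acetal
Product: 22 aldehyde (C11 formyl)
Conditions: pyridinium p-toluenesulfonate, acetone–H2O, 60 °C
Reagents that add atoms: water, O
Why: Acid-catalysed acetal hydrolysis frees the C11 aldehyde while the hindered silyl ether and the sulfone survive.

Step 13
Reactants: 22 aldehyde
Product: 23 terminal alkyne (C11≡C13)
Conditions: dimethyl (1-diazo-2-oxopropyl)phosphonate, K2CO3, MeOH, 0 to 20 °C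
Reagents that add atoms: dimethyl (1-diazo-2-oxopropyl)phosphonate, COP(=O)(OC)C(=[N+]=[N-])C(C)=O
Why: Ohira–Bestmann homologation converts the aldehyde into the alkyne under carbonate conditions that leave the allylic sulfone untouched.

Step 14
Reactants: 23 terminal alkyne
Product: 25 methyl (E)-enoate (C11(CH3)=C13H–C14O2Me), via alkenylalane 24 (not isolated)
Conditions: Me3Al, Cp2ZrCl2 (0.3 equiv), CH2Cl2, 0 to 20 °C; then ClCO2Me, 0 °C
Reagents that add atoms: trimethylaluminium, C[Al](C)C; methyl chloroformate, COC(=O)Cl
Why: Zirconium-catalysed syn-carboalumination of the alkyne (Negishi carboalumination) places the C12 methyl on C11 and aluminium on C13, and acylation with retention gives the (E)-trisubstituted enoate with C10 trans to C14.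

Step 15
Reactants: 25 methyl (E)-enoate
Product: 26 (E)-allylic alcohol (C14–OH)
Conditions: i-Bu2AlH, CH2Cl2, −78 °C
Reagents that add atoms: none
Why: Hydride 1,2-reduction of the conjugated ester gives the allylic alcohol without affecting the sulfone or the silyl ether.

Step 16
Reactants: 26 (E)-allylic alcohol
Product: 27 (E)-allylic bromide (C14–Br)
Conditions: MsCl, Et3N, THF, −40 °C; then LiBr, 0 °C
Reagents that add atoms: lithium bromide, [Li+].[Br-]
Why: Mesylation and SN2 displacement by bromide give the primary allylic bromide with the alkene geometry unchanged.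

Step 17
Reactants: 27 (E)-allylic bromide
Product: 28 ten-membered (E,E)-diene sulfone (ring C8–C9–C10–C11–C13–C14–C15–C16–C18–C19; both C15 epimers)
Conditions: NaN(SiMe3)2, THF, 50 °C, slow addition (final 2 mM)
Reagents that add atoms: none
Why: Intramolecular SN2 alkylation of the sulfone-stabilised allyl carbanion at C15 by the allylic bromide at C14 under high dilution closes the ten-membered ring, a macrocyclisation type established for head-to-tail closure of germacrane chains.

Step 18
Reactants: 28 macrocyclic sulfone
Product: 29 (E,E)-cyclodeca-1,5-diene fused to the norbornane at C8–C19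
Conditions: PdCl2(dppp) (5 mol %), LiBHEt3, THF, 0 °C
Reagents that add atoms: none
Why: Palladium-catalysed reductive desulfonylation through a π-allyl complex delivers hydride to the less hindered terminus C15, so the (E)-C16=C18 alkene stays in place.

Step 19
Reactants: 29 (E,E)-cyclodecadiene
Product: 30 bromo alcohol, target skeleton with C20–OTBS and the C16 epimer (equatorial OH, axial methyl)
Conditions: NBS, acetone–H2O (5:1), 0 °C
Reagents that add atoms: N-bromosuccinimide, O=C1CCC(=O)N1Br; water, O
Why: Bromonium formation at C11=C13 from the ring periphery triggers transannular attack of C18 on C11 through a chair–chair array (bromonium-induced cation–olefin cyclisation as known for germacrane dienes), which sets equatorial bromine at C13, the axial C12 methyl at C11 and H18 anti to H19 (allylic strain keeps H19 in the alkene plane, so C11 arrives on the face bearing C8), while water traps the C16 cation from the equatorial side.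

Step 20
Reactants: 30 bromo alcohol
Product: 31 exocyclic alkene (C16=C17H2)
Conditions: POCl3, pyridine, 0 to 40 °C
Reagents that add atoms: none
Why: E2 elimination of the dichlorophosphate of the equatorial tertiary alcohol can use only an anti-periplanar hydrogen of the axial methyl group, which gives the exocyclic methylene.

Step 21
Reactants: 31 exocyclic alkene
Product: 33 C16 ketone, via ozonide 32 (not isolated)
Conditions: O3, CH2Cl2–MeOH, −78 °C; then Me2S
Reagents that add atoms: ozone, [O-][O+]=O
Why: Ozonolysis of the only alkene with reductive work-up gives the C16 ketone and leaves the bromide and silyl ether alone.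

Step 22
Reactants: 33 C16 ketone
Product: 34 C20 silyl ether of the target
Conditions: MeMgBr, CeCl3, THF, −78 °C
Reagents that add atoms: methylmagnesium bromide, C[Mg]Br
Why: The weakly basic organocerium reagent adds to the ketone from the equatorial side because the axial face is blocked by the syn-axial C12 methyl, which gives the axial tertiary alcohol (sets C16) without enolisation towards the γ-bromide.

Step 23
Reactants: 34 C20 silyl ether of the target
Product: 35 target CNP0295684.1
Conditions: HF·pyridine, THF, 0 to 20 °C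
Reagents that add atoms: none
Why: Fluoride-mediated desilylation frees the endo C20 alcohol and gives the target.

Compound list
1 | (S)-4-acetoxycyclopent-2-en-1-one | CC(=O)O[C@@H]1C=CC(=O)C1 | starting material
2 | 3-methylbuta-1,2-diene | CC(C)=C=C | starting material
3 | 1-lithio-3-methylbuta-1,2-diene (allenyllithium) | [Li]C=C=C(C)C | intermediate
4 | lithium bis(3-methylbuta-1,2-dienyl)cuprate | [Li+].CC(C)=C=C[Cu-]C=C=C(C)C | intermediate
5 | (3R,4S)-4-acetoxy-3-(3-methylbuta-1,2-dienyl)cyclopentan-1-one (allenyl trans to acetoxy) | CC(=O)O[C@@H]1[C@@H](C=C=C(C)C)CC(=O)C1 | intermediate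
6 | (S)-4-(3-methylbuta-1,2-dienyl)cyclopent-2-en-1-one | O=C1C=C[C@@H](C=C=C(C)C)C1 | intermediate
7 | 2-(2-bromoethyl)-1,3-dioxolane | BrCCC1OCCO1 | starting material
8 | [2-(1,3-dioxolan-2-yl)ethyl]magnesium bromide | Br[Mg]CCC1OCCO1 | intermediate
9 | (4S)-1-[2-(1,3-dioxolan-2-yl)ethyl]-4-(3-methylbuta-1,2-dienyl)cyclopent-2-en-1-ol, both C1 epimers | OC1(CCC2OCCO2)C=C[C@@H](C=C=C(C)C)C1 | intermediate
10 | (5R)-5-(3-methylbuta-1,2-dienyl)-3-[2-(1,3-dioxolan-2-yl)ethyl]cyclopent-2-en-1-one | O=C1C=C(CCC2OCCO2)C[C@@H]1C=C=C(C)C | intermediate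
11 | 1-[2-(1,3-dioxolan-2-yl)ethyl]-7-(propan-2-ylidene)tricyclo[3.2.0.0(3,6)]heptan-4-one (C20 ketone, new bonds C8–C4 and C19–C5, C6 as in 10) | O=C1[C@@H]2[C@H]3C(=C(C)C)[C@]2(CCC4OCCO4)C[C@@H]13 | intermediate
12 | 4-[2-(1,3-dioxolan-2-yl)ethyl]-5-(propan-2-ylidene)bicyclo[2.2.1]heptan-2-one (C20 ketone, C19 methylene, chain on bridgehead C8) | CC(C)=C1C[C@H]2C[C@]1(CCC3OCCO3)CC2=O | intermediate
13 | 4-[2-(1,3-dioxolan-2-yl)ethyl]-5-endo-isopropylbicyclo[2.2.1]heptan-2-one | CC(C)[C@@H]1C[C@H]2C[C@]1(CCC3OCCO3)CC2=O | intermediate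
14 | methacrolein (2-methylprop-2-enal) | CC(=C)C=O | starting material
15 | lithium enolate of 13 (C19=C20–OLi) | CC(C)[C@@H]1C[C@H]2C[C@]1(CCC3OCCO3)C=C2O[Li] | intermediate
16 | 13 with a 1-hydroxy-2-methylprop-2-enyl group exo on C19 (H19 endo, both C18 epimers) | CC(C)[C@@H]1C[C@H]2C[C@]1(CCC3OCCO3)[C@H](C(O)C(C)=C)C2=O | intermediate
17 | benzenesulfenate ester of 16 (C18–O–SPh) | CC(C)[C@@H]1C[C@H]2C[C@]1(CCC3OCCO3)[C@H](C(OSc3ccccc3)C(C)=C)C2=O | intermediate
18 | 13 with an (E)-2-methyl-3-(phenylsulfinyl)prop-1-enyl group exo on C19 (both sulfur epimers) | CC(C)[C@@H]1C[C@H]2C[C@]1(CCC3OCCO3)[C@H](/C=C(\C)CS(=O)c3ccccc3)C2=O | intermediate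
19 | endo-C20 alcohol of 18 | CC(C)[C@@H]1C[C@H]2C[C@]1(CCC3OCCO3)[C@H](/C=C(\C)CS(=O)c3ccccc3)[C@H]2O | intermediate
20 | sulfone of 19 (C15–SO2Ph, (E)-C16=C18, C20 endo OH) | CC(C)[C@@H]1C[C@H]2C[C@]1(CCC3OCCO3)[C@H](/C=C(\C)CS(=O)(=O)c3ccccc3)[C@H]2O | intermediate
21 | tert-butyldimethylsilyl ether of 20 (C20–OTBS) | CC(C)[C@@H]1C[C@H]2C[C@]1(CCC3OCCO3)[C@H](/C=C(\C)CS(=O)(=O)c3ccccc3)[C@H]2O[Si](C)(C)C(C)(C)C | intermediate
22 | aldehyde from 21 (C11 formyl) | CC(C)[C@@H]1C[C@H]2C[C@]1(CCC=O)[C@H](/C=C(\C)CS(=O)(=O)c3ccccc3)[C@H]2O[Si](C)(C)C(C)(C)C | intermediate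
23 | terminal alkyne from 22 (C11≡C13) | CC(C)[C@@H]1C[C@H]2C[C@]1(CCC#C)[C@H](/C=C(\C)CS(=O)(=O)c3ccccc3)[C@H]2O[Si](C)(C)C(C)(C)C | intermediate
24 | (E)-alkenyl(dimethyl)alane from 23 (C12 methyl on C11, aluminium on C13) | CC(C)[C@@H]1C[C@H]2C[C@]1(CC/C(C)=C/[Al](C)C)[C@H](/C=C(\C)CS(=O)(=O)c3ccccc3)[C@H]2O[Si](C)(C)C(C)(C)C | intermediate
25 | methyl (E)-enoate (C11(CH3)=C13H–C14O2Me) | CC(C)[C@@H]1C[C@H]2C[C@]1(CC/C(C)=C/C(=O)OC)[C@H](/C=C(\C)CS(=O)(=O)c3ccccc3)[C@H]2O[Si](C)(C)C(C)(C)C | intermediate
26 | (E)-allylic alcohol (C14–OH) | CC(C)[C@@H]1C[C@H]2C[C@]1(CC/C(C)=C/CO)[C@H](/C=C(\C)CS(=O)(=O)c3ccccc3)[C@H]2O[Si](C)(C)C(C)(C)C | intermediate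
27 | (E)-allylic bromide (C14–Br) | CC(C)[C@@H]1C[C@H]2C[C@]1(CC/C(C)=C/CBr)[C@H](/C=C(\C)CS(=O)(=O)c3ccccc3)[C@H]2O[Si](C)(C)C(C)(C)C | intermediate
28 | ten-membered (E,E)-diene sulfone (C14–C15 bond closed, SO2Ph on C15, both C15 epimers) | CC(C)[C@@H]1C[C@H]2C[C@@]13CC/C(C)=C/CC(S(=O)(=O)c4ccccc4)/C(C)=C/[C@@H]3[C@H]2O[Si](C)(C)C(C)(C)C | intermediate
29 | (E,E)-cyclodeca-1,5-diene fused to the norbornane at C8–C19 (C11=C13 and C16=C18, C20–OTBS) | CC(C)[C@@H]1C[C@H]2C[C@@]13CC/C(C)=C/CC/C(C)=C/[C@@H]3[C@H]2O[Si](C)(C)C(C)(C)C | intermediate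
30 | bromo alcohol: target skeleton with C20–OTBS and the C16 epimer (equatorial OH, axial methyl) | CC(C)[C@@H]1C[C@H]2C[C@@]13CC[C@]1(C)[C@@H](Br)CC[C@](C)(O)[C@H]1[C@@H]3[C@H]2O[Si](C)(C)C(C)(C)C | intermediate
31 | exocyclic alkene (C16=C17H2) | CC(C)[C@@H]1C[C@H]2C[C@@]13CC[C@]1(C)[C@@H](Br)CCC(=C)[C@H]1[C@@H]3[C@H]2O[Si](C)(C)C(C)(C)C | intermediate
32 | ozonide of 31 (spiro 1,2,4-trioxolane at C16) | CC(C)[C@@H]1C[C@H]2C[C@@]13CC[C@]1(C)[C@@H](Br)CCC4(OCOO4)[C@H]1[C@@H]3[C@H]2O[Si](C)(C)C(C)(C)C | intermediate
33 | C16 ketone (trans-fused rings A and B, C13 equatorial Br, C20–OTBS) | CC(C)[C@@H]1C[C@H]2C[C@@]13CC[C@]1(C)[C@@H](Br)CCC(=O)[C@H]1[C@@H]3[C@H]2O[Si](C)(C)C(C)(C)C | intermediate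
34 | C20 tert-butyldimethylsilyl ether of the target | CC(C)[C@@H]1C[C@H]2C[C@@]13CC[C@]1(C)[C@@H](Br)CC[C@@](C)(O)[C@H]1[C@@H]3[C@H]2O[Si](C)(C)C(C)(C)C | intermediate
35 | CNP0295684.1 (C13 equatorial Br, C16 axial OH, C20 endo OH, C4 endo isopropyl) | CC(C)[C@@H]1C[C@H]2C[C@@]13CC[C@]1(C)[C@@H](Br)CC[C@@](C)(O)[C@H]1[C@@H]3[C@H]2O | target

Total step count: 23. Longest linear sequence: 23 steps (1 to 35).

Steps most likely to fail:

Step 4. The diradical may close in the straight sense, revert with loss of the allene, or close too slowly to the strained cage. Fallback: setting out from 10, a tin hydride radical reductive cyclisation (Bu3SnH, AIBN, benzene, 80 °C) forms the O-stannyl ketyl, whose β-carbon radical at C8 adds to the central allene carbon C4 in a five-membered closure; hydrogen transfer to the allyl radical and hydrolysis of the tin enolate should give 12 directly. This makes no new compound (F0) and comes back to the route at 12.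

Step 17. Intermolecular alkylation, SN2′ attack or elimination may outrun closure of the ten-membered ring. Fallback: setting out from 26, the alcohol is converted with ClCO2Me and pyridine into the allylic methyl carbonate F1, which is cyclised by palladium-catalysed allylic alkylation (Tsuji–Trost macrocyclisation, Pd(PPh3)4, dppe, THF, reflux, slow addition). The released methoxide deprotonates the allyl sulfone, and the π-allyl complex is attacked at its less substituted terminus C14. This comes back to the route at 28.

Step 19. Water may capture the bromonium ion before the transannular bond forms, the other alkene may be brominated, or the chair–chair pairing may be lost. Fallback: setting out from 29, mercury-mediated transannular cyclisation with Hg(OCOCF3)2 in aqueous MeNO2 and ligand exchange with KBr give the organomercuric bromide F2; brominative demercuration (Br2, LiBr, pyridine) then comes back to the route at 30.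

Further compounds
F0 | step 4 | none | none
F1 | step 17 | allylic methyl carbonate of 26 (C14–OCO2Me) | CC(C)[C@@H]1C[C@H]2C[C@]1(CC/C(C)=C/COC(=O)OC)[C@H](/C=C(\C)CS(=O)(=O)c3ccccc3)[C@H]2O[Si](C)(C)C(C)(C)C
F2 | step 19 | C13 organomercuric bromide of the cyclised skeleton (C16 equatorial OH, C20–OTBS) | CC(C)[C@@H]1C[C@H]2C[C@@]13CC[C@]1(C)[C@@H]([Hg]Br)CC[C@](C)(O)[C@H]1[C@@H]3[C@H]2O[Si](C)(C)C(C)(C)C
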